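The constants of the steps are hidden, so any reckoning for this flask has to start from the charges and the two earlier runs.

| flask | starting material | protic impurity | remark | time |
|---|---|---|---|---|
| autumn | 0.75 M | 0.75 M | run made earlier |  |
| summer | 3 M | 0.75 M | run made earlier |  |
| flask | 1.5 M | 0.750 M |  | 12 min |

| run | time / min | isomer of the product / % | target / % |
|---|---|---|---|
| autumn | 0.250 | 4.9 | 23.8 |
| autumn | 0.417 | 6.6 | 21.8 |
| autumn | 0.833 | 9.8 | 19.6 |
| autumn | 1.33 | 8.1 | 15.7 |
| autumn | 2.50 | 7.8 | 12.2 |
| autumn | 4.00 | 5.5 | 9.2 |
| autumn | 8.00 | 3.9 | 5.5 |
| summer | 0.250 | 5.4 | 24.2 |
| summer | 0.417 | 8.6 | 22.8 |
| summer | 0.833 | 9.4 | 20.9 |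
| summer | 1.33 | 10.0 | 19.7 |
| summer | 2.50 | 9.5 | 19.4 |
| summer | 4.00 | 9.4 | 18.2 |
| summer | 8.00 | 7.8 | 18.8 |

(each reading ± 0.5 percentage points)

1. time up to 12 min at which isomer of the product stands highest
2. the amount of isomer of the product, in percent of the starting material charged, at that time
3. earliest time at which at least nineteen twentieths of that best amount are there, in min
4. latest time at which they still are, in min

- steps under discussion: starting material <-> target; starting material + protic impurity -> quenched substrate; target <-> isomer of the product

Both runs carried the same [protic impurity], and their highest readings of isomer of the product are 9.8% in autumn and 10.0% in summer; these are single scattered readings, and the gap between the two readings is smaller than the scatter. One chemist therefore calls the flask a repeat of the autumn run, since its [protic impurity] matches autumn's. The isomer should rise to about 9.90% and then keep sinking as autumn's did, to 3.9% at 8.00 min.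

The other chemist counts what can be lost. In the flask the protic impurity is the limiting reagent of the quench. If one impurity quenches one starting material, the live pool of starting material, target and isomer stops falling at a floor of 50.0% of the charge. The same count gives summer 75.0%. Summer's last three isomer readings average 8.90%, and dividing by that floor gives 11.9%. This is the isomer share, the part of the live pool that stands as isomer once the pool has stopped shrinking. So the flask should not sink as autumn did but level off near 5.95%.

My own reckoning joins the two. I take the peak from the runs as the large quantity and compute the later fall as a correction of 4 percentage points. The window should close between autumn's decline, already 8.1% at 1.33 min, and summer's plateau, still 9.4% at 4.00 min.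

The forecast sides with the second chemist, saying “Isomer chases 0.125 × pool and peaks where the curves cross”, and gives 9.5% at 0.92 min, with a window from 0.62 min to 1.4 min.

    starting material ⇌ target (K = 0.390, k = 0.230 /s)
    starting material + protic impurity → quenched substrate (k = 0.0130 /M/s)
    target ⇌ isomer of the product (K = 0.500, k = 0.0200 /s)

The simulated flask peaks at 9.29% at 1.03 min, and the window asked for runs from 0.670 min to 1.64 min. The autumn picture has its region up to the peak: autumn without scatter reaches 9.05%, and the flask still has 50.5% of its impurity charge at 1.03 min. At 12.0 min, with 0.59% of the impurity left, the flask holds 6.19% of isomer, against 5.95% from share times floor. The neighbour charged with 0.60 M keeps 30% of its impurity. Its live pool at the end is 12.4% of its charge, the isomer share of that pool comes to 1.48%, and the neighbour stands at 1.60%.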